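## Retrosynthetic overview

1. Target ⇒ 7-endo-prenyl type A bicyclo[3.3.1]nonane trione (nemorosone constitution). The key bond is O–C2'' of the 1,2-dioxepane, closed by a peroxyl radical inside an aerobic manganese cascade that also forms C3–C2', C3'–O and C3''–OOH.
2. That trione ⇒ type A hydroxy-adamantane, by retro-aldol opening and two Wittig reactions that turn the C7 formyl carbon into the endo prenyl group.
3. Hydroxy-adamantane ⇒ dearomatised acylphloroglucinol carrying a 2-formyl-3-methylbut-2-enyl chain, by acid-mediated aldol/Michael cage closure.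
4. Dearomatised compound ⇒ clusiaphenone B + 2-(bromomethyl)-3-methylbut-2-enal, by enantioselective alkylative dearomatisation (the only enantio-determining step).
5. Ring order: ring A (from the arene) → ring B with the adamantane cage → cage opened to the bicyclo[3.3.1] core → seven-membered carbocycle (homoadamantane) → 1,2-dioxepane.

Numbering used in the text: C1 benzoyl bridgehead, C2/C4/C9 carbonyl carbons, C3, C5 prenyl bridgehead, C6 (CH2), C7, C8 (CMe2). C1'–C3' are the carbons of the former C7-prenyl group, C1''–C3'' those of the former C3-prenyl group, and C10 is the carbinol carbon of the adamantane.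

Assumption 1: the cinchonidine-derived ammonium salt in step 5 is taken to give the (S) quaternary carbon of 8; if it gives the mirror image, its cinchonine-derived pseudo-enantiomer is used instead.

Assumption 2: 9 is drawn as the C10 epimer with OH on the C4/C6 side; any other C10 epimer converges in step 7, where C10 becomes sp2.

## Route

Step 1
Reactants: 1 2,4,6-trihydroxybenzophenone; 2 prenyl bromide (1-bromo-3-methylbut-2-ene)
Product: 3 clusiaphenone B
Conditions: 2 (2.1 equiv), 5% aq KOH, 0 °C
Reagents that add atoms: none
Why: Double C-prenylation of the acylphloroglucinol phenolate (electrophilic aromatic C-alkylation) at the two free ring carbons; no stereocentre is formed.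

Step 2
Reactants: 4 diethyl 2-(propan-2-ylidene)malonate
Product: 5 2-(propan-2-ylidene)propane-1,3-diol
Conditions: i-Bu2AlH (4.4 equiv), CH2Cl2, −78 → 0 °C; aq. KNaC4H4O6 (potassium sodium tartrate)
Reagents that add atoms: none
Why: 1,2-reduction of both conjugated esters to allylic alcohols by the aluminium hydride (ester reduction), leaving the tetrasubstituted alkene untouched.

Step 3
Reactants: 5 2-(propan-2-ylidene)propane-1,3-diol
Product: 6 2-(hydroxymethyl)-3-methylbut-2-enal
Conditions: activated MnO2 (8 equiv), CH2Cl2, 23 °C, stopped when 5 is consumed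
Reagents that add atoms: none
Why: Allylic alcohol oxidation with MnO2; once one alcohol is an enal the second, now on an electron-poor alkene, is oxidised much more slowly.

Step 4
Reactants: 6 2-(hydroxymethyl)-3-methylbut-2-enal
Product: 7 2-(bromomethyl)-3-methylbut-2-enal
Conditions: PBr3 (0.4 equiv), Et2O, 0 °C; used crude
Reagents that add atoms: phosphorus tribromide, BrP(Br)Br
Why: SN2 bromination of the primary allylic alcohol through its phosphite ester; the aldehyde is inert to PBr3 at 0 °C.

Step 5
Reactants: 3 clusiaphenone B; 7 2-(bromomethyl)-3-methylbut-2-enal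
Product: 8 dearomatised enal (6S)
Conditions: 7 (1.2 equiv), O-allyl-N-(9-anthracenylmethyl)cinchonidinium bromide (10 mol%), CsOH·H2O (2.2 equiv), 4 Å molecular sieves, CH2Cl2, −60 °C; AcOH quench
Reagents that add atoms: none
Why: Alkylative dearomatisation (C-alkylation of the phloroglucinolate at a prenyl-bearing carbon, SN2 at the allylic bromide) under chiral ion-pair phase-transfer catalysis; the ammonium cation selects one of the two enantiotopic faces at a prenyl-bearing carbon and so sets the quaternary centre (later C5), which controls every cage stereocentre.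

Step 6
Reactants: 8 dearomatised enal
Product: 9 type A hydroxy-adamantane
Conditions: conc. aq HCl (2 equiv), THF, 0 → 23 °C
Reagents that add atoms: none
Why: Acid-mediated cyclisation cascade (reversible aldol addition of the more nucleophilic C3 enol to the protonated aldehyde, then Michael/Prins-type closure of the C1 enol onto the CMe2 carbon C8); because the chain sits on one face at C5, the cage fixes C1, C3 and C7 relative to C5, and only the carbinol centre C10 is free.

Step 7
Reactants: 9 type A hydroxy-adamantane
Product: 11 7-endo-(2-oxoethyl) bicyclic trione, via enol ether 10 (not isolated)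
Conditions: Ph3P(CH2OMe)Cl (4 equiv), KN(SiMe3)2 (3.9 equiv), THF, 0 → 23 °C; then 2 M aq HCl, 23 °C
Reagents that add atoms: (methoxymethyl)triphenylphosphonium chloride, COC[P+](c1ccccc1)(c1ccccc1)c1ccccc1.[Cl-]; water, O
Why: Retro-aldol/Wittig homologation: the potassium alkoxide of 9 fragments to the stabilised trione enolate and the endo C7 aldehyde, which the methoxymethylene ylide traps (Wittig reaction) before it can epimerise, and acid hydrolysis of the enol ether gives the one-carbon-longer aldehyde with C7 still endo.

Step 8
Reactants: 11 7-endo-(2-oxoethyl) bicyclic trione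
Product: 12 7-endo-prenyl type A trione (1S,5S,7S)
Conditions: i-PrPPh3I (4 equiv), n-BuLi (3.9 equiv), THF, −78 → 23 °C; aq. NH4Cl
Reagents that add atoms: isopropyltriphenylphosphonium iodide, CC(C)[P+](c1ccccc1)(c1ccccc1)c1ccccc1.[I-]
Why: Wittig olefination with the isopropylidene ylide builds the trisubstituted alkene of the C7 prenyl group; the enol is masked as its enolate, the hindered non-enolisable C9 and benzoyl ketones do not react, and no stereocentre is touched.

Step 9
Reactants: 12 7-endo-prenyl type A trione
Product: 14 target CNP0215795.1, via hydroperoxide 13 (not isolated)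
Conditions: Mn(OAc)3·2H2O (10 mol%), O2 (1 atm), AcOH/CF3CH2OH 1:1 (0.01 M), 23 °C, dark
Reagents that add atoms: dioxygen, O=O
Why: Proposed new method: a manganese-relay aerobic bis-peroxidative bicyclisation — trivalent manganese oxidises the C2–C4 enol of 12 to the C3 radical, which closes the seven-membered carbocycle onto C2' of the endo C7-prenyl group (the only alkene within reach; the CMe2 end swings to the C4/C6 side away from the axial C8 methyl, setting C2'); the tertiary C3' radical captures O2; the C3'-peroxyl radical (or hydroperoxide 13, which trivalent manganese re-oxidises to the same radical) adds 7-exo to C2'' of the C3-prenyl group held geminal to it, forming the key O–C2'' bond of the 1,2-dioxepane (chair-like transition state with the new CMe2 radical pseudo-equatorial on the C4 side, setting C2''); a second O2 is captured and divalent manganese reduces the terminal peroxyl radical to the hydroperoxide while returning to the trivalent state; the closest known reaction type is the manganese triacetate-mediated aerobic peroxidation of 1,3-dicarbonyls with alkenes to 1,2-dioxan-3-ols and the O2-terminated oxidative radical cyclisation of dearomatised acylphloroglucinols, here extended to an intramolecular relay with two O2 captures and a 7-exo peroxyl-radical ring closure.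

## Compound list

1 | 2,4,6-trihydroxybenzophenone | O=C(c1ccccc1)c1c(O)cc(O)cc1O | starting material
2 | prenyl bromide (1-bromo-3-methylbut-2-ene) | CC(C)=CCBr | starting material
3 | clusiaphenone B, phenyl [2,4,6-trihydroxy-3,5-bis(3-methylbut-2-enyl)phenyl] ketone (achiral) | CC(C)=CCc1c(O)c(CC=C(C)C)c(O)c(C(=O)c2ccccc2)c1O | intermediate
4 | diethyl 2-(propan-2-ylidene)malonate | CCOC(=O)C(=C(C)C)C(=O)OCC | starting material
5 | 2-(propan-2-ylidene)propane-1,3-diol | CC(C)=C(CO)CO | intermediate
6 | 2-(hydroxymethyl)-3-methylbut-2-enal | CC(C)=C(CO)C=O | intermediate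
7 | 2-(bromomethyl)-3-methylbut-2-enal | CC(C)=C(CBr)C=O | intermediate
8 | (6S)-2-benzoyl-6-(2-formyl-3-methylbut-2-enyl)-3,5-dihydroxy-4,6-bis(3-methylbut-2-enyl)cyclohexa-2,4-dien-1-one (tautomer drawn; C6 is the later C5) | O=C1C(C(=O)c2ccccc2)=C(O)C(CC=C(C)C)=C(O)[C@]1(CC=C(C)C)CC(C=O)=C(C)C | intermediate
9 | 1-benzoyl-10-hydroxy-8,8-dimethyl-3,5-bis(3-methylbut-2-enyl)adamantane-2,4,9-trione (OH on the C4/C6 side; cage configuration as in the SMILES) | CC(C)=CC[C@]12C[C@@H]3[C@H](O)[C@](CC=C(C)C)(C1=O)C(=O)[C@](C(=O)c1ccccc1)(C2=O)C3(C)C | intermediate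
10 | 1-benzoyl-4-hydroxy-7-endo-(2-methoxyethenyl)-8,8-dimethyl-3,5-bis(3-methylbut-2-enyl)bicyclo[3.3.1]non-3-ene-2,9-dione (E/Z mixture; C1, C5, C7 arranged as in 12) | CC(C)=CC[C@@]12C[C@H](C=COC)C(C)(C)[C@@](C(=O)c3ccccc3)(C1=O)C(=O)C(CC=C(C)C)=C2O | intermediate
11 | 1-benzoyl-4-hydroxy-8,8-dimethyl-3,5-bis(3-methylbut-2-enyl)-7-endo-(2-oxoethyl)bicyclo[3.3.1]non-3-ene-2,9-dione (open form; in equilibrium with its C3–C2' aldol) | CC(C)=CC[C@@]12C[C@H](CC=O)C(C)(C)[C@@](C(=O)c3ccccc3)(C1=O)C(=O)C(CC=C(C)C)=C2O | intermediate
12 | (1S,5S,7S)-1-benzoyl-4-hydroxy-8,8-dimethyl-3,5,7-tris(3-methylbut-2-enyl)bicyclo[3.3.1]non-3-ene-2,9-dione (C7 prenyl endo, syn to C3; descriptors for the tautomer drawn) | CC(C)=CC[C@@]12C[C@H](CC=C(C)C)C(C)(C)[C@@](C(=O)c3ccccc3)(C1=O)C(=O)C(CC=C(C)C)=C2O | intermediate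
13 | homoadamantane hydroperoxide: C3–C2' bonded cage trione with 2-hydroperoxypropan-2-yl on C2' (on the C4/C6 side), C3 and C5 prenyl, C1 benzoyl, C8 gem-dimethyl | CC(C)=CC[C@]12C[C@@H]3C[C@H](C(C)(C)OO)[C@](CC=C(C)C)(C1=O)C(=O)[C@](C(=O)c1ccccc1)(C2=O)C3(C)C | intermediate
14 | target CNP0215795.1: homoadamantane trione with a 1,2-dioxepane fused at C3–C2' (O–O between C3' and C2''), 2-hydroperoxypropan-2-yl on C2'', C5 prenyl, C1 benzoyl | CC(C)=CC[C@]12C[C@@H]3C[C@@H]4C(C)(C)OO[C@H](C(C)(C)OO)C[C@@]4(C1=O)C(=O)[C@](C(=O)c1ccccc1)(C2=O)C3(C)C | target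

## Step count and risks

Total step count: 9. Longest linear sequence: 8 steps (4 → 5 → 6 → 7 → 8 → 9 → 11 → 12 → 14). From 1 the sequence is 6 steps.

**Step 9 (the proposed new cascade).** Risks: direct O2 capture at C3 before the carbocyclisation; a slow 7-exo peroxyl closure that lets 13 rest as its peroxy-hemiketal with the C4 ketone or decay; and the wrong epimer at C2''. The C2'' selectivity is a prediction from the transition-state model, not an established result.
Fallback with known chemistry, setting out from 12 and coming back at 14: the two stages are separated. Stoichiometric Mn(OAc)3·2H2O (2.2 equiv) in AcOH under air at 23 °C performs the known O2-terminated oxidative radical cyclisation, and hydroperoxide 13 is isolated. 13 is then treated with t-BuON=NOt-Bu (10 mol%) and t-BuOOH (2 equiv) under O2 in benzene at 40 °C. This is the known hyponitrite-initiated peroxyl-radical chain cyclisation–oxygenation of unsaturated hydroperoxides and gives 14, with epimers at C2'' separated by chromatography. This fallback makes no compound outside the list (F0).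

**Step 6 (acid cage closure).** Risks: the chain may close onto C3 instead of C1 (type B connectivity), and the prenyl groups may be hydrochlorinated or cyclised onto enol oxygens.
Fallback setting out from 8 and coming back at 9: C3 is switched off before ring B is closed. Me3SiCHN2 in toluene/MeOH methylates the non-chelated C4 hydroxyl to give the methyl enol ether of 8 F5, in which C1 is the only enolisable carbon. CF3CO2H in CH2Cl2 at 0 °C then effects the acid-catalysed intramolecular Michael addition of the C1 enol to the enal, giving the type A bicyclic aldehyde methyl ether F6 (C7 epimers). LiCl in DMSO at 120 °C cleaves the methyl ether; the freed C3 enolate closes by aldol addition onto the endo aldehyde (the exo epimer equilibrates through its enol) to give 9.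

**Step 5 (enantioselective alkylative dearomatisation).** Risks: low enantioselectivity with an SN2 electrophile, and O-alkylation.
Fallback setting out from 3 (with 7) and coming back at 9: resolution instead of asymmetric catalysis. Alkylation with Bu4NBr in place of the chiral salt gives 8 together with its mirror image ent-8 F1. HCl/THF as in step 6 gives 9 together with ent-9 F2. Esterification with (S)-2-methoxy-2-phenylacetic acid (DCC, DMAP, CH2Cl2) gives the (S)-O-methylmandelate of 9 F3 and the (S)-O-methylmandelate of ent-9 F4, which are separated by chromatography or crystallisation. K2CO3 in MeOH, then dilute HCl, cleaves F3 and returns 9; the transient retro-aldol re-closes on acidification.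

## Further compounds

F1 | step 5 | ent-8, (6R)-2-benzoyl-6-(2-formyl-3-methylbut-2-enyl)-3,5-dihydroxy-4,6-bis(3-methylbut-2-enyl)cyclohexa-2,4-dien-1-one | O=C1C(C(=O)c2ccccc2)=C(O)C(CC=C(C)C)=C(O)[C@@]1(CC=C(C)C)CC(C=O)=C(C)C
F2 | step 5 | ent-9, mirror image of the type A hydroxy-adamantane | CC(C)=CC[C@@]12C[C@H]3[C@@H](O)[C@@](CC=C(C)C)(C1=O)C(=O)[C@@](C(=O)c1ccccc1)(C2=O)C3(C)C
F3 | step 5 | (S)-2-methoxy-2-phenylacetate (O-methylmandelate) ester of 9 at the C10 oxygen | CC(C)=CC[C@]12C[C@@H]3[C@H](OC(=O)[C@@H](OC)c4ccccc4)[C@](CC=C(C)C)(C1=O)C(=O)[C@](C(=O)c1ccccc1)(C2=O)C3(C)C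
F4 | step 5 | (S)-2-methoxy-2-phenylacetate (O-methylmandelate) ester of ent-9 at the C10 oxygen | CC(C)=CC[C@@]12C[C@H]3[C@@H](OC(=O)[C@@H](OC)c4ccccc4)[C@@](CC=C(C)C)(C1=O)C(=O)[C@@](C(=O)c1ccccc1)(C2=O)C3(C)C
F5 | step 6 | methyl enol ether of 8 (OMe on the C4 oxygen, next to the quaternary carbon) | O=C1C(C(=O)c2ccccc2)=C(O)C(CC=C(C)C)=C(OC)[C@]1(CC=C(C)C)CC(C=O)=C(C)C
F6 | step 6 | 1-benzoyl-7-formyl-4-methoxy-8,8-dimethyl-3,5-bis(3-methylbut-2-enyl)bicyclo[3.3.1]non-3-ene-2,9-dione (endo-formyl epimer shown) | CC(C)=CC[C@@]12C[C@H](C=O)C(C)(C)[C@@](C(=O)c3ccccc3)(C1=O)C(=O)C(CC=C(C)C)=C2OC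
F0 | step 9 | none | none
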